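**Retrosynthetic overview**

- The target comes from bis-angeloylation of the anti-1,3-diol. The diol comes from a tricyclic bis-enone by ligand-controlled β-borylation/oxidation (C9–O) and hydroxyl-directed reduction (C7–O).
- The tricycle is opened at the C9–C10 bond (quaternary carbon, seven-membered ring). This bond is closed last, by a hydrogen-atom-transfer-initiated radical 7-endo cyclization of a methylenecyclobutane onto a tethered β-ethoxy enone.
- The bicyclo[3.1.1]heptenone core (cyclobutane and six-membered ring formed together) comes from an intramolecular vinylketene–alkene [2+2] of an acyclic dienoic acid. Methylenation and ester-to-β-ethoxy-enone conversion follow.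
- The dienoic acid comes from a catalytic asymmetric vinylogous Mukaiyama aldol. Its carbinol is a temporary stereo-relay that fixes the absolute sense of the [2+2] and is later oxidised to the enone carbonyl.
- Building blocks: methyl isobutyrate, 3-(dimethylamino)acrolein, methyl 3-methylbut-2-enoate, (Z)-1-bromo-2-ethoxyethene, CH2Br2 and angelic acid.

Assumption: both esters are (Z)-2-methylbut-2-enoates (angelates) and the target is (4R,5S,7S,9S,10R,11R) as read from the SMILES; tricyclic compounds are named on the longipinane skeleton (tricyclo[5.4.0.0^{2,8}]undecane: C1 enone carbonyl, C2=C3, cyclobutane C4/C5/C10/C11, C6 gem-dimethyl carbon, C7–C9 the oxygenated chain, C10 methyl-bearing quaternary carbon), bicyclic ones as bicyclo[3.1.1]heptanes.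

**Route**

Step 1
Reactants: 1 methyl 2-methylpropanoate; 2 (2E)-3-(dimethylamino)prop-2-enal
Product: 4 methyl (3E)-2,2-dimethyl-5-oxopent-3-enoate, via aldol adduct 3 (not isolated)
Conditions: LiN(iPr)2, THF, −78 °C; 2, −78 to 0 °C; then 1 M HCl, rt
Reagents that add atoms: water, O
Why: The lithium ester enolate adds to the aldehyde carbon of the vinylogous formamide (aldol-type addition), and aqueous acid then hydrolyses the enamine and eliminates water, which can only give the conjugated (E)-enal because the α-carbon is quaternary (3-(dimethylamino)acrolein used as a malonaldehyde equivalent); no stereocentre is formed.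

Step 2
Reactants: 5 methyl 3-methylbut-2-enoate
Product: 6 tert-butyl[(1-methoxy-3-methylbuta-1,3-dien-1-yl)oxy]dimethylsilane
Conditions: LiN(iPr)2, THF, −78 °C; t-BuMe2SiCl, DMPU, −78 °C to rt
Reagents that add atoms: tert-butyldimethylsilyl chloride, CC(C)(C)[Si](C)(C)Cl
Why: Kinetic γ-deprotonation of the enoate and O-silylation of the dienolate give the silyl dienol ether needed for a vinylogous Mukaiyama aldol (silyl ketene acetal formation).

Step 3
Reactants: 4 methyl (3E)-2,2-dimethyl-5-oxopent-3-enoate; 6 tert-butyl[(1-methoxy-3-methylbuta-1,3-dien-1-yl)oxy]dimethylsilane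
Product: 7 dimethyl (2E,5R,6E)-5-hydroxy-3,8,8-trimethylnona-2,6-dienedioate
Conditions: SiCl4 (1.1 equiv), Denmark (R,R)-binaphthyldiamine bisphosphoramide (5 mol %), iPr2NEt (10 mol %), CH2Cl2, −78 °C; aq. NaHCO3
Reagents that add atoms: none
Why: In this Denmark vinylogous Mukaiyama aldol the phosphoramide-bound chlorosilyl cation activates the enal for γ-selective 1,2-addition and shields one aldehyde face, so the catalyst sets the C5 carbinol as (R) (the antipodal catalyst gives the antipode) and the new enoate is (E).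

Step 4
Reactants: 7 dimethyl (2E,5R,6E)-5-hydroxy-3,8,8-trimethylnona-2,6-dienedioate
Product: 8 (2E,5R,6E)-5-hydroxy-9-methoxy-3,8,8-trimethyl-9-oxonona-2,6-dienoic acid
Conditions: LiOH·H2O (1.2 equiv), THF/H2O 3:1, 0 °C to rt; 1 M HCl to pH 3
Reagents that add atoms: lithium hydroxide, [Li+].[OH-]
Why: Saponification discriminates sterically, cleaving the β,β-disubstituted enoate while the α,α-disubstituted (neopentyl-type) methyl ester stays intact at room temperature; the (E)-acid cannot lactonise and no stereocentre is touched.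

Step 5
Reactants: 8 (2E,5R,6E)-5-hydroxy-9-methoxy-3,8,8-trimethyl-9-oxonona-2,6-dienoic acid
Product: 9 triethylsilyl (2E,5R,6E)-9-methoxy-3,8,8-trimethyl-9-oxo-5-(triethylsilyloxy)nona-2,6-dienoate
Conditions: Et3SiCl (2.5 equiv), imidazole (3 equiv), CH2Cl2, 0 °C to rt; filter, concentrate
Reagents that add atoms: chlorotriethylsilane, CC[Si](Cl)(CC)CC
Why: Silylation protects the carbinol as a triethylsilyl ether and turns the acid into a silyl ester, so the acid chloride can be made in the next step without free HCl.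

Step 6
Reactants: 9 triethylsilyl (2E,5R,6E)-9-methoxy-3,8,8-trimethyl-9-oxo-5-(triethylsilyloxy)nona-2,6-dienoate
Product: 12 methyl 2-methyl-2-[(4R,7S)-2-methyl-6-oxo-4-(triethylsilyloxy)bicyclo[3.1.1]hept-2-en-7-yl]propanoate (C7 chain anti to the C2–C4 bridge), via acid chloride 10 (not isolated), via vinylketene 11 (not isolated)
Conditions: (COCl)2, DMF (cat.), CH2Cl2, 0 °C to rt; evaporate; slow addition to Et3N (3 equiv), PhMe, 110 °C, 0.005 M
Reagents that add atoms: none
Why: Oxalyl chloride converts the silyl ester into the acid chloride, Et3N effects 1,4-dehydrochlorination to the vinylketene, and an intramolecular crossed ketene–alkene [2+2] cycloaddition (chrysanthenone-type) forms the cyclobutanone and the six-membered ring at once; suprafacial addition to the (E)-alkene places the ester chain anti on C7, and the silyloxy carbon in the tether is expected to select the alkene face that leaves OSiEt3 on the less hindered side of the carbonyl bridge, fixing C1, C5 and C7 in absolute terms (the minor diastereomer is removed by chromatography).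

Step 7
Reactants: 12 methyl 2-methyl-2-[(4R,7S)-2-methyl-6-oxo-4-(triethylsilyloxy)bicyclo[3.1.1]hept-2-en-7-yl]propanoate
Product: 13 methyl 2-methyl-2-[(4R,7S)-2-methyl-6-methylidene-4-(triethylsilyloxy)bicyclo[3.1.1]hept-2-en-7-yl]propanoate
Conditions: Zn, CH2Br2, TiCl4, THF (pre-formed Lombardo reagent); 12, CH2Cl2, 0 °C to rt
Reagents that add atoms: dibromomethane, BrCBr
Why: The Lombardo methylenation reagent olefinates the strained, non-enolisable cyclobutanone under non-basic conditions and leaves the hindered ester and the silyl ether alone; no stereocentre changes.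

Step 8
Reactants: 13 methyl 2-methyl-2-[(4R,7S)-2-methyl-6-methylidene-4-(triethylsilyloxy)bicyclo[3.1.1]hept-2-en-7-yl]propanoate; 14 (Z)-1-bromo-2-ethoxyethene
Product: 17 (1E)-1-ethoxy-4-[(4R,7S)-4-hydroxy-2-methyl-6-methylidenebicyclo[3.1.1]hept-2-en-7-yl]-4-methylpent-1-en-3-one, via ethoxyvinyllithium 15 (not isolated), via silylated enone 16 (not isolated)
Conditions: 14 (3.5 equiv), t-BuLi (7 equiv), THF, −78 °C; 13, −78 to −30 °C; aq. NH4Cl; then PPTS (cat.), EtOH, rt
Reagents that add atoms: none
Why: Bromine–lithium exchange gives the configurationally stable (Z)-alkoxyvinyllithium, whose addition–elimination at the ester stops at the ketone because the product is a deactivated vinylogous ester, and pyridinium tosylate in ethanol then removes the triethylsilyl group and equilibrates the enol ether to (E) (acyl substitution followed by acid-catalysed desilylation).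

Step 9
Reactants: 17 (1E)-1-ethoxy-4-[(4R,7S)-4-hydroxy-2-methyl-6-methylidenebicyclo[3.1.1]hept-2-en-7-yl]-4-methylpent-1-en-3-one
Product: 18 (1E)-1-ethoxy-4-methyl-4-[(7S)-2-methyl-6-methylidene-4-oxobicyclo[3.1.1]hept-2-en-7-yl]pent-1-en-3-one
Conditions: MnO2 (20 equiv), CH2Cl2, rt
Reagents that add atoms: none
Why: MnO2 oxidises only the allylic alcohol (verbenol-to-verbenone type allylic oxidation), which erases the relay stereocentre and turns the ring alkene into an enone that does not accept a hydrogen atom in the next step.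

Step 10
Reactants: 18 (1E)-1-ethoxy-4-methyl-4-[(7S)-2-methyl-6-methylidene-4-oxobicyclo[3.1.1]hept-2-en-7-yl]pent-1-en-3-one
Product: 20 longipina-2,8-diene-1,7-dione (ring-fusion configuration as in 26), via ethoxy ketone 19 (not isolated)
Conditions: Fe(acac)3 (30 mol %), PhSiH3 (2.5 equiv), EtOH/(CH2OH)2 5:1, 60 °C, 0.01 M; then DBU (2 equiv), CH2Cl2, rt
Reagents that add atoms: none
Why: Proposed new method: hydrogen-atom transfer from the iron hydride formed from Fe(acac)3 and PhSiH3 to the exocyclic methylene reversibly gives the tertiary cyclobutyl radical carrying the new methyl group; the anti chain on C5 can reach only the anti lobe of this radical, so 7-endo Giese addition to the β-carbon of the (E)-β-ethoxy enone forms the C9–C10 bond with the methyl forced syn to the enone bridge (the C10 quaternary stereocentre is set by the tether), the α-keto radical is reduced and protonated, and DBU then eliminates ethanol (E1cB) to remove the uncontrolled C9 centre; the closest known chemistry is iron-hydride reductive olefin–enone coupling and radical cyclization onto β-alkoxyacrylates.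

Step 11
Reactants: 20 longipina-2,8-diene-1,7-dione
Product: 22 (9S)-9-hydroxylongipin-2-ene-1,7-dione, via boryl ketone 21 (not isolated)
Conditions: CuCl (5 mol %), 1-[2-(diphenylphosphino)ferrocenyl]ethyldicyclohexylphosphine (Josiphos, 6 mol %, enantiomer chosen for 9S), NaOtBu (10 mol %), B2pin2 (1.2 equiv), MeOH (2 equiv), THF, rt; then NaBO3·4H2O, THF/H2O, rt
Reagents that add atoms: sodium perborate, [Na+].[O-]OB=O
Why: In this copper-catalysed asymmetric conjugate borylation the ligand-bound Cu–Bpin species adds only to the disubstituted cycloheptenone (the β,β-disubstituted ring enone is too hindered), the ligand chooses between two substrate faces that are nearly equivalent, and perborate oxidation with retention gives the (9S)-alcohol.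

Step 12
Reactants: 22 (9S)-9-hydroxylongipin-2-ene-1,7-dione
Product: 23 (7S,9S)-7,9-dihydroxylongipin-2-en-1-one
Conditions: Me4NBH(OAc)3 (5 equiv), MeCN/AcOH 1:1, −25 °C
Reagents that add atoms: none
Why: In the Evans–Saksena reduction the C9 hydroxyl binds the triacetoxyborohydride and delivers hydride intramolecularly to C7, giving the 1,3-anti diol with (7S) configuration while the unchelated enone carbonyl is not reduced.

Step 13
Reactants: 23 (7S,9S)-7,9-dihydroxylongipin-2-en-1-one; 24 (2Z)-2-methylbut-2-enoic acid (angelic acid)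
Product: 26 (4R,5S,7S,9S,10R,11R)-7,9-bis[(2Z)-2-methylbut-2-enoyloxy]longipin-2-en-1-one (CNP0236543.7), via mixed anhydride 25 (not isolated)
Conditions: 24 (4 equiv), 2,4,6-Cl3C6H2COCl (4 equiv), Et3N (6 equiv), PhMe, rt; then 23, PhMe, 80 °C
Reagents that add atoms: none
Why: Acylation through the preformed angelic 2,4,6-trichlorobenzoic mixed anhydride without DMAP (Yamaguchi-type esterification) esterifies both hindered secondary alcohols without Z-to-E isomerisation to the tiglate; no stereocentre changes.

**Compound list**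

1 | methyl 2-methylpropanoate | COC(=O)C(C)C | starting material
2 | (2E)-3-(dimethylamino)prop-2-enal | CN(C)/C=C/C=O | starting material
3 | methyl (4E)-5-(dimethylamino)-3-hydroxy-2,2-dimethylpent-4-enoate (racemic, lithium alkoxide in the flask) | COC(=O)C(C)(C)C(O)/C=C/N(C)C | intermediate
4 | methyl (3E)-2,2-dimethyl-5-oxopent-3-enoate | COC(=O)C(C)(C)/C=C/C=O | intermediate
5 | methyl 3-methylbut-2-enoate | COC(=O)C=C(C)C | starting material
6 | tert-butyl[(1-methoxy-3-methylbuta-1,3-dien-1-yl)oxy]dimethylsilane | COC(=CC(C)=C)O[Si](C)(C)C(C)(C)C | intermediate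
7 | dimethyl (2E,5R,6E)-5-hydroxy-3,8,8-trimethylnona-2,6-dienedioate | COC(=O)/C=C(\C)C[C@@H](O)/C=C/C(C)(C)C(=O)OC | intermediate
8 | (2E,5R,6E)-5-hydroxy-9-methoxy-3,8,8-trimethyl-9-oxonona-2,6-dienoic acid | OC(=O)/C=C(\C)C[C@@H](O)/C=C/C(C)(C)C(=O)OC | intermediate
9 | triethylsilyl (2E,5R,6E)-9-methoxy-3,8,8-trimethyl-9-oxo-5-(triethylsilyloxy)nona-2,6-dienoate | CC[Si](CC)(CC)OC(=O)/C=C(\C)C[C@@H](O[Si](CC)(CC)CC)/C=C/C(C)(C)C(=O)OC | intermediate
10 | methyl (3E,5R,7E)-9-chloro-2,2,7-trimethyl-9-oxo-5-(triethylsilyloxy)nona-3,7-dienoate | ClC(=O)/C=C(\C)C[C@@H](O[Si](CC)(CC)CC)/C=C/C(C)(C)C(=O)OC | intermediate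
11 | methyl (3E,6Z)-2,2,7-trimethyl-9-oxo-5-(triethylsilyloxy)nona-3,6,8-trienoate (vinylketene, silyloxy carbon configured as in 9) | O=C=C/C(C)=C\[C@@H](O[Si](CC)(CC)CC)/C=C/C(C)(C)C(=O)OC | intermediate
12 | methyl 2-methyl-2-[(4R,7S)-2-methyl-6-oxo-4-(triethylsilyloxy)bicyclo[3.1.1]hept-2-en-7-yl]propanoate (C7 chain anti, silyloxy on the C6 side) | COC(=O)C(C)(C)[C@@H]1[C@@H]2C(=O)[C@H]1C(C)=C[C@H]2O[Si](CC)(CC)CC | intermediate
13 | methyl 2-methyl-2-[(4R,7S)-2-methyl-6-methylidene-4-(triethylsilyloxy)bicyclo[3.1.1]hept-2-en-7-yl]propanoate | COC(=O)C(C)(C)[C@@H]1[C@@H]2C(=C)[C@H]1C(C)=C[C@H]2O[Si](CC)(CC)CC | intermediate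
14 | (Z)-1-bromo-2-ethoxyethene | CCO/C=C\Br | starting material
15 | (Z)-(2-ethoxyethenyl)lithium | CCO/C=C\[Li] | intermediate
16 | (1Z)-1-ethoxy-4-methyl-4-[(4R,7S)-2-methyl-6-methylidene-4-(triethylsilyloxy)bicyclo[3.1.1]hept-2-en-7-yl]pent-1-en-3-one | CCO/C=C\C(=O)C(C)(C)[C@@H]1[C@@H]2C(=C)[C@H]1C(C)=C[C@H]2O[Si](CC)(CC)CC | intermediate
17 | (1E)-1-ethoxy-4-[(4R,7S)-4-hydroxy-2-methyl-6-methylidenebicyclo[3.1.1]hept-2-en-7-yl]-4-methylpent-1-en-3-one | CCO/C=C/C(=O)C(C)(C)[C@@H]1[C@@H]2C(=C)[C@H]1C(C)=C[C@H]2O | intermediate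
18 | (1E)-1-ethoxy-4-methyl-4-[(7S)-2-methyl-6-methylidene-4-oxobicyclo[3.1.1]hept-2-en-7-yl]pent-1-en-3-one (C7 chain anti) | CCO/C=C/C(=O)C(C)(C)[C@@H]1[C@@H]2C(=C)[C@H]1C(C)=CC2=O | intermediate
19 | 9-ethoxylongipin-2-ene-1,7-dione (both C9 epimers) | O=C1CC(OCC)[C@@]2(C)[C@@H]3C(=O)C=C(C)[C@H]2[C@@H]3C1(C)C | intermediate
20 | longipina-2,8-diene-1,7-dione (ring-fusion configuration as in 26) | O=C1C=C[C@@]2(C)[C@@H]3C(=O)C=C(C)[C@H]2[C@@H]3C1(C)C | intermediate
21 | 9-(4,4,5,5-tetramethyl-1,3,2-dioxaborolan-2-yl)longipin-2-ene-1,7-dione (C9 configured as the C–O bond of 22) | O=C1C[C@H](B4OC(C)(C)C(C)(C)O4)[C@@]2(C)[C@@H]3C(=O)C=C(C)[C@H]2[C@@H]3C1(C)C | intermediate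
22 | (9S)-9-hydroxylongipin-2-ene-1,7-dione | O=C1C[C@H](O)[C@@]2(C)[C@@H]3C(=O)C=C(C)[C@H]2[C@@H]3C1(C)C | intermediate
23 | (7S,9S)-7,9-dihydroxylongipin-2-en-1-one | O[C@H]1C[C@H](O)[C@@]2(C)[C@@H]3C(=O)C=C(C)[C@H]2[C@@H]3C1(C)C | intermediate
24 | (2Z)-2-methylbut-2-enoic acid (angelic acid) | C/C=C(/C)C(=O)O | starting material
25 | (2Z)-2-methylbut-2-enoic 2,4,6-trichlorobenzoic anhydride | C/C=C(/C)C(=O)OC(=O)c1c(Cl)cc(Cl)cc1Cl | intermediate
26 | (4R,5S,7S,9S,10R,11R)-7,9-bis[(2Z)-2-methylbut-2-enoyloxy]longipin-2-en-1-one | C/C=C(/C)C(=O)O[C@H]1C[C@H](OC(=O)/C(C)=C\C)[C@@]2(C)[C@@H]3C(=O)C=C(C)[C@H]2[C@@H]3C1(C)C | target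

**Step count and risks**

Total step count: 13. Longest linear sequence: 12 steps (steps 1 and 3 to 13; the branch through step 2 is equally long).

The three steps most likely to fail:

Step 6 (crossed vinylketene cycloaddition). A 1,2-disubstituted alkene is a weak ketenophile, so the yield may be low, the fused bicyclo[3.2.0] isomer may compete, and the facial control by the silyloxy carbon is a prediction. If the facial preference is the reverse of that assumed, the antipodal catalyst in step 3 corrects it, because the relay centre is erased in step 9. The fallback sets out from 9 (through the same acid chloride 10) and comes back at 12. Acid chloride 10 is quenched with pyrrolidine to give methyl (3E,5R,7E)-2,2,7-trimethyl-9-oxo-9-(pyrrolidin-1-yl)-5-(triethylsilyloxy)nona-3,7-dienoate F1. Tf2O and 2,4,6-collidine in 1,2-dichloroethane at 80 °C turn this amide into a vinyl keteniminium ion (Ghosez chemistry), a much stronger electrophile than the ketene. It adds across the same alkene to give the cyclobutaniminium triflate F2, and aqueous NaHCO3 hydrolyses F2 to 12.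

Step 10 (radical 7-endo closure at a quaternary carbon). The cyclization may be too slow against reduction of the radical or of the acceptor. The fallback replaces the radical closure by a palladium-mediated one; it sets out from 13 and comes back at 20. LiC≡CSiMe3 with BF3·OEt2 (THF, −78 °C) converts the ester of 13 into the silylated ynone F3. Bu4NF buffered with AcOH removes both silyl groups to give the hydroxy ynone F4. NaI in AcOH adds HI to give the (Z)-β-iodo enone alcohol F5, and MnO2 gives the (Z)-β-iodo enone ketone F6. A reductive Heck reaction (Pd(OAc)2, PPh3, HCO2Na, DMF, 80 °C) then closes the ring: the vinylpalladium species adds 7-exo to the exocyclic methylene, forming the same C9–C10 bond with the same tether-enforced configuration. The resulting neopentyl palladium alkyl has no β-hydrogen and is reduced by formate to the methyl group, giving 20 directly.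

Step 13 (double angeloylation of two neopentyl-type secondary alcohols). Conversion may stall at the mono-ester, or partial isomerisation to tiglate may occur. The fallback builds the angelate double bonds on the molecule; it sets out from 23 and comes back at 26. Both alcohols are esterified with 2-[bis(2,2,2-trifluoroethoxy)phosphoryl]propanoic acid (DCC, DMAP, CH2Cl2) to give the bis(phosphonopropanoate) F7. KN(SiMe3)2 with 18-crown-6 in THF at −78 °C followed by acetaldehyde (Still–Gennari olefination) then forms both (Z)-2-methylbut-2-enoates and gives 26.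

Further compounds
F1 | step 6 | methyl (3E,5R,7E)-2,2,7-trimethyl-9-oxo-9-(pyrrolidin-1-yl)-5-(triethylsilyloxy)nona-3,7-dienoate | O=C(/C=C(\C)C[C@@H](O[Si](CC)(CC)CC)/C=C/C(C)(C)C(=O)OC)N1CCCC1
F2 | step 6 | 1-[(4R,7S)-7-(1-methoxy-2-methyl-1-oxopropan-2-yl)-2-methyl-4-(triethylsilyloxy)bicyclo[3.1.1]hept-2-en-6-ylidene]pyrrolidinium trifluoromethanesulfonate | COC(=O)C(C)(C)[C@@H]1[C@@H]2C(=[N+]3CCCC3)[C@H]1C(C)=C[C@H]2O[Si](CC)(CC)CC.[O-]S(=O)(=O)C(F)(F)F
F3 | step 10 | 4-methyl-4-[(4R,7S)-2-methyl-6-methylidene-4-(triethylsilyloxy)bicyclo[3.1.1]hept-2-en-7-yl]-1-(trimethylsilyl)pent-1-yn-3-one | C[Si](C)(C)C#CC(=O)C(C)(C)[C@@H]1[C@@H]2C(=C)[C@H]1C(C)=C[C@H]2O[Si](CC)(CC)CC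
F4 | step 10 | 4-[(4R,7S)-4-hydroxy-2-methyl-6-methylidenebicyclo[3.1.1]hept-2-en-7-yl]-4-methylpent-1-yn-3-one | C#CC(=O)C(C)(C)[C@@H]1[C@@H]2C(=C)[C@H]1C(C)=C[C@H]2O
F5 | step 10 | (1Z)-4-[(4R,7S)-4-hydroxy-2-methyl-6-methylidenebicyclo[3.1.1]hept-2-en-7-yl]-1-iodo-4-methylpent-1-en-3-one | I/C=C\C(=O)C(C)(C)[C@@H]1[C@@H]2C(=C)[C@H]1C(C)=C[C@H]2O
F6 | step 10 | (1Z)-1-iodo-4-methyl-4-[(7S)-2-methyl-6-methylidene-4-oxobicyclo[3.1.1]hept-2-en-7-yl]pent-1-en-3-one | I/C=C\C(=O)C(C)(C)[C@@H]1[C@@H]2C(=C)[C@H]1C(C)=CC2=O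
F7 | step 13 | (7S,9S)-1-oxolongipin-2-ene-7,9-diyl bis{2-[bis(2,2,2-trifluoroethoxy)phosphoryl]propanoate} | CC(P(=O)(OCC(F)(F)F)OCC(F)(F)F)C(=O)O[C@H]1C[C@H](OC(=O)C(C)P(=O)(OCC(F)(F)F)OCC(F)(F)F)[C@@]2(C)[C@@H]3C(=O)C=C(C)[C@H]2[C@@H]3C1(C)C
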